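**Retrosynthetic overview**
- Eritrichin comes from global hydrogenolysis of its heptabenzyl derivative. No alkene is left at that stage, so benzyl can be used on every OH and on the CO2H.
- The second naphthalene ring comes from a light-driven dehydrogenative [4+2] benzannulation. It forms C2–C3 (caffeoyl Cα to alkyne CH) and C4–C4a (alkyne C(Ar) to caffeoyl C6).
- The four-atom partner is perbenzylated natural (R)-rosmarinic acid. It already holds ring A, the ester link, the danshensu unit and the only stereocentre.
- The two-atom partner is 3,4-bis(benzyloxy)phenylacetylene, made by one-carbon homologation of the aldehyde.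
- Ring order: all three benzene rings are bought. The only ring formed is the second naphthalene ring, in the key step.

Assumption: natural (R)-(+)-rosmarinic acid, 3,4-bis(benzyloxy)benzaldehyde, benzyl bromide and the Ohira–Bestmann reagent are taken as catalogue chemicals.

**Step 1**
Reactants: 1 (R)-rosmarinic acid
Product: 2 benzyl (2R)-3-[3,4-bis(benzyloxy)phenyl]-2-{[(2E)-3-[3,4-bis(benzyloxy)phenyl]prop-2-enoyl]oxy}propanoate (pentabenzyl rosmarinate)
Conditions: BnBr (6 equiv), K2CO3 (6 equiv), DMF, 0 °C → rt, 16 h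
Reagents that add atoms: benzyl bromide, BrCc1ccccc1
Why: Williamson-type SN2 O-benzylation of the four phenoxides and the carboxylate, in which carbonate at or below rt does not enolise the α-acyloxy ester, so the purchased (R)-centre is carried through unchanged.

**Step 2**
Reactants: 3 3,4-bis(benzyloxy)benzaldehyde
Product: 5 4-ethynyl-1,2-bis(benzyloxy)benzene, via 4-(2-diazoethenyl)-1,2-bis(benzyloxy)benzene 4 (not isolated)
Conditions: Ohira–Bestmann reagent (1.3 equiv), K2CO3 (2 equiv), MeOH–THF 2:1, rt, 12 h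
Reagents that add atoms: dimethyl (1-diazo-2-oxopropyl)phosphonate, COP(=O)(OC)C(=[N+]=[N-])C(C)=O
Why: Ohira–Bestmann variant of the Seyferth–Gilbert homologation, in which methoxide deacetylates the reagent, the diazophosphonate anion olefinates the aldehyde (HWE type) to diazoalkene 4, and 4 loses N2 with a 1,2-H shift to give the terminal alkyne, the benzyl ethers being inert to K2CO3/MeOH.

**Step 3 (key step)**
Reactants: 2 pentabenzyl rosmarinate; 5 4-ethynyl-1,2-bis(benzyloxy)benzene (2.5 equiv, added in portions)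
Product: 6 benzyl (2R)-3-[3,4-bis(benzyloxy)phenyl]-2-({6,7-bis(benzyloxy)-4-[3,4-bis(benzyloxy)phenyl]naphthalene-2-carbonyl}oxy)propanoate (heptabenzyl eritrichin)
Conditions: [Mes-Acr-Me]ClO4 (5 mol %), Co(dmgH)2(py)Cl (8 mol %), DCE–HFIP 4:1 (0.05 M), 450 nm LEDs, Ar, 25 °C, 24 h, no base
Reagents that add atoms: none
Why: Proposed new method: a dehydrogenative photoredox/cobaloxime [4+2] benzannulation in which a cinnamate ester (a β-acceptor-substituted styrene) is the four-atom partner for a terminal aryl alkyne; excited Mes-Acr+ (E* about +2.1 V vs SCE) oxidises the 3,4-dialkoxycinnamate (or the equally electron-rich alkyne, both entries converging) to a radical cation with spin and charge on Cα, the same C8 position through which dialkoxycinnamates dimerise oxidatively; Cα bonds to the unhindered terminal alkyne carbon to give an aryl-stabilised vinyl distonic radical cation, which closes a six-membered ring onto caffeoyl C6 (para to the 3-OBn group and less hindered than C2, hence the 6,7-dioxygenation); loss of H+ re-aromatises ring A, Co(II) removes the activated C2–H as Co(III)–H, this gives H2 with H+, and Acr• returns Co(III) to Co(II); aromatisation makes the sequence irreversible, E/Z scrambling of 2 is irrelevant because Cα becomes sp3 on the way, holes parked on the saturated danshensu ring are repaired by back electron transfer in the base-free HFIP medium, and the (R)-centre is not touched; closest known reaction type: the acridinium/cobaloxime oxidant-free [4+2] annulation of α-substituted styrenes with alkynes to naphthalenes, which has not been shown for cinnamates.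

**Step 4**
Reactants: 6 heptabenzyl eritrichin
Product: 7 eritrichin, (2R)-3-(3,4-dihydroxyphenyl)-2-{[4-(3,4-dihydroxyphenyl)-6,7-dihydroxynaphthalene-2-carbonyl]oxy}propanoic acid
Conditions: H2 (1 atm), 10 % Pd/C, THF–MeOH 1:1, rt, 12 h; filter under Ar
Reagents that add atoms: none
Why: Heterogeneous catalytic hydrogenolysis cleaves the six ArO–CH2Ph bonds and the benzyl ester under neutral conditions, while the naphthalene, the naphthoate ester and the homobenzylic C–O bond at the (R)-centre are inert at 1 atm, so no epimerisation can occur.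

**Compound list**
1 | (R)-rosmarinic acid | O=C(O[C@H](Cc1ccc(O)c(O)c1)C(=O)O)/C=C/c1ccc(O)c(O)c1 | starting material
2 | benzyl (2R)-3-[3,4-bis(benzyloxy)phenyl]-2-{[(2E)-3-[3,4-bis(benzyloxy)phenyl]prop-2-enoyl]oxy}propanoate | O=C(O[C@H](Cc1ccc(OCc2ccccc2)c(OCc2ccccc2)c1)C(=O)OCc1ccccc1)/C=C/c1ccc(OCc2ccccc2)c(OCc2ccccc2)c1 | intermediate
3 | 3,4-bis(benzyloxy)benzaldehyde | O=Cc1ccc(OCc2ccccc2)c(OCc2ccccc2)c1 | starting material
4 | 4-(2-diazoethenyl)-1,2-bis(benzyloxy)benzene (not isolated) | [N-]=[N+]=C=Cc1ccc(OCc2ccccc2)c(OCc2ccccc2)c1 | intermediate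
5 | 4-ethynyl-1,2-bis(benzyloxy)benzene | C#Cc1ccc(OCc2ccccc2)c(OCc2ccccc2)c1 | intermediate
6 | benzyl (2R)-3-[3,4-bis(benzyloxy)phenyl]-2-({6,7-bis(benzyloxy)-4-[3,4-bis(benzyloxy)phenyl]naphthalene-2-carbonyl}oxy)propanoate | O=C(O[C@H](Cc1ccc(OCc2ccccc2)c(OCc2ccccc2)c1)C(=O)OCc1ccccc1)c1cc(-c2ccc(OCc3ccccc3)c(OCc3ccccc3)c2)c2cc(OCc3ccccc3)c(OCc3ccccc3)cc2c1 | intermediate
7 | eritrichin | O=C(O[C@H](Cc1ccc(O)c(O)c1)C(=O)O)c1cc(-c2ccc(O)c(O)c2)c2cc(O)c(O)cc2c1 | target

**Total step count:** 4. **Longest linear sequence:** 3 (1 → 2 → 6 → 7).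

**Steps most likely to fail**

**Step 3 (the proposed new step).**
Risks:
- Oxidative 8–8′ homodimerisation of 2.
- Radical-cation dimerisation of 5.
- Benzylic deprotonation and cobalt-mediated desaturation at the danshensu CH2, which would destroy the stereocentre.
- Over-oxidation of the electron-rich product.

The fallback uses known chemistry only. It sets out from 3 and comes back at 6.
- Stobbe condensation of 3 with dimethyl succinate (NaOMe, MeOH, reflux) gives (E)-4-[3,4-bis(benzyloxy)phenyl]-3-(methoxycarbonyl)but-3-enoic acid F1.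
- Ac2O/NaOAc at reflux closes the ring by acylation para to the 3-OBn group and gives methyl 4-acetoxy-6,7-bis(benzyloxy)-2-naphthoate F2.
- K2CO3/MeOH frees methyl 6,7-bis(benzyloxy)-4-hydroxy-2-naphthoate F3.
- Tf2O/pyridine gives methyl 6,7-bis(benzyloxy)-4-(trifluoromethylsulfonyloxy)-2-naphthoate F4.
- Suzuki coupling with commercial 3,4-bis(benzyloxy)phenylboronic acid (Pd(PPh3)4, K2CO3, dioxane–H2O, 90 °C) gives methyl 6,7-bis(benzyloxy)-4-[3,4-bis(benzyloxy)phenyl]-2-naphthoate F5.
- LiOH (THF–MeOH–H2O) gives 6,7-bis(benzyloxy)-4-[3,4-bis(benzyloxy)phenyl]-2-naphthoic acid F6.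
- In parallel, commercial sodium (R)-danshensu with BnBr/K2CO3 in DMF gives benzyl (2R)-3-[3,4-bis(benzyloxy)phenyl]-2-hydroxypropanoate F7.
- Steglich esterification of F6 with F7 (EDC·HCl, DMAP, CH2Cl2, 0 °C) gives 6. The configuration is retained because the C–O bond at the stereocentre is not touched.

**Step 1.**
Risks:
- Carbonate-induced partial racemisation.
- E1cB loss of the caffeate from the α-acyloxy ester.
- Incomplete pentabenzylation.
- C-benzylation.

The fallback builds 2 from separately protected halves instead of alkylating the intact ester. It sets out from 3 and comes back at 2.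
- Knoevenagel–Doebner condensation of 3 with malonic acid (pyridine, cat. piperidine, 90 °C) gives (E)-3-[3,4-bis(benzyloxy)phenyl]prop-2-enoic acid F8.
- F8 is joined to the alcohol F7, made as described above, by Steglich esterification (EDC·HCl, DMAP, CH2Cl2, 0 °C) to give 2.

**Step 4.**
Risks:
- Stalling at partly debenzylated, poorly soluble intermediates.
- Catalyst poisoning.
- Air oxidation of the hexaphenol during filtration.

The fallback replaces hydrogenolysis by Lewis-acid cleavage with a cation trap. It sets out from 6 and comes back at 7.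
- BCl3 (12 equiv) and pentamethylbenzene (15 equiv) in CH2Cl2 at −78 °C cleave the benzyl groups.
- A MeOH quench followed by reversed-phase purification gives 7.
- The benzyl cations are captured by the arene, and the ester and the stereocentre are left alone at this temperature.

**Further compounds**
F1 | step 3 | (E)-4-[3,4-bis(benzyloxy)phenyl]-3-(methoxycarbonyl)but-3-enoic acid | COC(=O)/C(CC(=O)O)=C/c1ccc(OCc2ccccc2)c(OCc2ccccc2)c1
F2 | step 3 | methyl 4-acetoxy-6,7-bis(benzyloxy)-2-naphthoate | COC(=O)c1cc(OC(C)=O)c2cc(OCc3ccccc3)c(OCc3ccccc3)cc2c1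
F3 | step 3 | methyl 6,7-bis(benzyloxy)-4-hydroxy-2-naphthoate | COC(=O)c1cc(O)c2cc(OCc3ccccc3)c(OCc3ccccc3)cc2c1
F4 | step 3 | methyl 6,7-bis(benzyloxy)-4-(trifluoromethylsulfonyloxy)-2-naphthoate | COC(=O)c1cc(OS(=O)(=O)C(F)(F)F)c2cc(OCc3ccccc3)c(OCc3ccccc3)cc2c1
F5 | step 3 | methyl 6,7-bis(benzyloxy)-4-[3,4-bis(benzyloxy)phenyl]-2-naphthoate | COC(=O)c1cc(-c2ccc(OCc3ccccc3)c(OCc3ccccc3)c2)c2cc(OCc3ccccc3)c(OCc3ccccc3)cc2c1
F6 | step 3 | 6,7-bis(benzyloxy)-4-[3,4-bis(benzyloxy)phenyl]-2-naphthoic acid | OC(=O)c1cc(-c2ccc(OCc3ccccc3)c(OCc3ccccc3)c2)c2cc(OCc3ccccc3)c(OCc3ccccc3)cc2c1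
F7 | step 3 | benzyl (2R)-3-[3,4-bis(benzyloxy)phenyl]-2-hydroxypropanoate | O[C@H](Cc1ccc(OCc2ccccc2)c(OCc2ccccc2)c1)C(=O)OCc1ccccc1
F8 | step 1 | (E)-3-[3,4-bis(benzyloxy)phenyl]prop-2-enoic acid | OC(=O)/C=C/c1ccc(OCc2ccccc2)c(OCc2ccccc2)c1
F0 | step 4 | none | none
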